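In the violet run the other capture product gains on the target: 4.2% against 2.7% at 0.500 h, but 26.0% against 5.9% at 2.50 h, so the ratio of the two accumulated amounts climbs from 1.56 to 4.41.

| flask | substrate | first nucleophile | solid second nucleophile | remark | time |
|---|---|---|---|---|---|
| violet | 0.025 M | 1.05 equiv | 1 equiv | run made earlier |  |
| flask | 0.050 M | 1.05 equiv | 1.00 equiv |  | 25 h |

violet run (percent of the substrate charged)

| time / h | other capture product / % | target / % |
|---|---|---|
| 0.500 | 4.2 | 2.7 |
| 1.00 | 9.4 | 4.3 |
| 1.50 | 15.7 | 5.0 |
| 2.00 | 20.6 | 4.9 |
| 2.50 | 26.0 | 5.9 |

(standard deviation of a reading: 0.5 percentage points)

- at the start none of the solid second nucleophile is in solution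

- ratio of other capture product to target at 15 min
- ratio of other capture product to target at 2.5 h
- ratio of other capture product to target at 25 h

The last row shows the target at 5.9% of the substrate, so c(first nucleophile) stays close to its charge. The climb is therefore read here as c(second nucleophile) rising from zero as the solid dissolves.

This reckoning assumes that the two nucleophiles compete and that c(second nucleophile) at a given hour is the same at either charge. The flask then has twice the c(first nucleophile) of the violet run, and its ratio should be lower by that factor.

The last row gives 0.110 M for the scaled ratio, meaning the ratio of accumulated products multiplied by the substrate concentration charged, taken at a given time of the run. Dividing by the flask's 0.050 M gives 2.20 at 2.5 h.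

The first row is the earlier one. A ratio starting from zero is taken as proportional to time there, which gives 0.389 at 15 min. Both values carry the scatter of the readings. The readings stop at 2.50 h, so for 25 h this reckoning expects only a ratio above the 2.5 h value.

The forecast, which runs the opposite way from this reckoning, gives 1.8, 6.3 and 15, holding that “doubling concentration should worsen the ratio”.

The flask gives 0.392, 2.05 and 3.82.

    substrate → intermediate (k = 0.200 /h)
    first nucleophile + intermediate → target (k = 8500 /M/h)
    second nucleophile + intermediate → other capture product (k = 1.20 × 10⁵ /M/h)
    intermediate → solvolysis product (k = 270 /h)
    intermediate → side product (k = 1.90 /h)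
    solid second nucleophile ⇌ second nucleophile, rate k6*(cs6 - [second nucleophile]) while solid is left; crystals form when [second nucleophile] > cs6 (solubility = 38.0 mM, k = 0.370 /h)

The scaled ratio stands the test in this flask at 2.5 h, 2.20 against 2.05. The neighbouring flask is charged with 0.12 M of substrate, with the same equivalents and time. Dividing the same scaled ratio by that charge gives 0.917 at 2.5 h, and that neighbour stands at 0.769. The early reckoning gives 0.162 at 15 min, and that neighbour stands at 0.162. At 25.0 h that neighbour holds 33.7% target against 55.4% other capture product, a ratio of 1.65, lower than the 3.82 of the flask.

The readings are simulated for an exercise, and the scatter is random.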